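**Retrosynthetic overview**

- Numbering: C1 = carboxyl carbon, C3–C6 = carbons of the 1,2-dioxane (ring B), C7–C10 = carbons of the oxolane (ring A), C11–C24 = triene chain. The strategy rests on the C3–O–O–C6 unit of ring B: two secondary carbons in a 1,4-relationship joined through the peroxide bond, the image of a 3,6-diol whose two C–O bonds are replaced with inversion.
- Last skeletal disconnection: both C–O bonds of ring B, giving the (3R,6R)-bis(triflate) 27 and bis(tributyltin) peroxide 26 (double SN2). C1 stays a silyl-protected alcohol until ring B exists and is then oxidised to the acid.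
- Diol 24 comes from a Z-selective Wittig reaction at C17=C18 (phosphonium salt 21 + enal 2), chelation-controlled reduction of C6 ketone 18, and a C5–C6 Grignard union of oxolane aldehyde 15 with the C1–C5 bromide 9 (C3 from asymmetric allylboration).
- Ring A is formed first, by trans-selective aerobic oxidative cyclisation of alkenol 13 (C10 from epoxide 11); ring B is formed last.

Key step: step 19

Remark: the target SMILES is read as (3S,6S,7S,10R), i.e. ring B is a trans-3,6-disubstituted 1,2-dioxane, ring A is a 2,5-trans-disubstituted oxolane, and C6/C7 are threo. The bis(triflate) therefore needs (3R,6R), which is erythro at C6/C7. Epoxide 11, bromochloride 10, distannoxane 25 [(Bu3Sn)2O], Co(modp)2 and (+)-Ipc2BOMe are taken as purchasable.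

**Route**

Step 1
Reactants: 1 pent-4-enal
Product: 2 (2E)-hepta-2,6-dienal
Conditions: Ph3P=CHCHO (1.0 equiv), toluene, 80 °C
Reagents that add atoms: (triphenylphosphoranylidene)acetaldehyde, O=CC=P(c1ccccc1)(c1ccccc1)c1ccccc1
Why: Wittig olefination with the stabilised formyl ylide should give the (E)-enal, the aldehyde being kept in slight excess to limit a second homologation.

Step 2
Reactants: 3 propane-1,3-diol
Product: 4 3-[(tert-butyldiphenylsilyl)oxy]propan-1-ol
Conditions: TBDPSCl (1 equiv), imidazole, CH2Cl2, 0 °C → rt, diol in fourfold excess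
Reagents that add atoms: tert-butyl(chloro)diphenylsilane, CC(C)(C)[Si](Cl)(c1ccccc1)c1ccccc1
Why: Silyl ether formation; the excess of the symmetrical diol should hold the reaction at monosilylation.

Step 3
Reactants: 4 3-[(tert-butyldiphenylsilyl)oxy]propan-1-ol
Product: 5 3-[(tert-butyldiphenylsilyl)oxy]propanal
Conditions: Dess–Martin periodinane, NaHCO3, CH2Cl2, 0 °C → rt
Reagents that add atoms: none
Why: Dess–Martin oxidation stops at the aldehyde, and the buffered non-basic medium avoids β-elimination of the silyloxy group.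

Step 4
Reactants: 5 3-[(tert-butyldiphenylsilyl)oxy]propanal
Product: 6 (3R)-1-[(tert-butyldiphenylsilyl)oxy]hex-5-en-3-ol
Conditions: (+)-Ipc2BOMe, allylMgBr, Et2O, −78 °C → rt; then 5, −78 °C; NaOH, H2O2
Reagents that add atoms: allylmagnesium bromide, C=CC[Mg]Br
Why: Brown asymmetric allylboration: the B-allyldiisopinocampheylborane made from (+)-Ipc2BOMe should deliver allyl to the Re face of the aldehyde through a chair transition state and so set C3 as (R).

Step 5
Reactants: 6 (3R)-1-[(tert-butyldiphenylsilyl)oxy]hex-5-en-3-ol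
Product: 7 (3R)-1-[(tert-butyldiphenylsilyl)oxy]-3-[(triethylsilyl)oxy]hex-5-ene
Conditions: TESCl, imidazole, CH2Cl2, 0 °C
Reagents that add atoms: chlorotriethylsilane, CC[Si](Cl)(CC)CC
Why: Standard silylation of the secondary alcohol; the triethylsilyl ether is chosen because it can later be cleaved without touching the primary TBDPS ether.

Step 6
Reactants: 7 (3R)-1-[(tert-butyldiphenylsilyl)oxy]-3-[(triethylsilyl)oxy]hex-5-ene
Product: 8 (3R)-5-[(tert-butyldiphenylsilyl)oxy]-3-[(triethylsilyl)oxy]pentan-1-ol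
Conditions: O3, CH2Cl2/MeOH, −78 °C; then NaBH4, −78 °C → rt
Reagents that add atoms: ozone, [O-][O+]=O
Why: Ozonolysis of the terminal alkene with reductive work-up should give the primary alcohol one carbon shorter, making C5 the carbinol carbon without touching C3.

Step 7
Reactants: 8 (3R)-5-[(tert-butyldiphenylsilyl)oxy]-3-[(triethylsilyl)oxy]pentan-1-ol
Product: 9 (3S)-1-bromo-5-[(tert-butyldiphenylsilyl)oxy]-3-[(triethylsilyl)oxy]pentane
Conditions: CBr4, PPh3, imidazole, CH2Cl2, 0 °C
Reagents that add atoms: tetrabromomethane, BrC(Br)(Br)Br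
Why: Appel bromination of the primary alcohol, buffered with imidazole so that the triethylsilyl ether is protected from adventitious acid (the descriptor changes to S by priority only).

Step 8
Reactants: 10 1-bromo-6-chlorohexane; 11 (2S)-2-(but-3-en-1-yl)oxirane
Product: 13 (5R)-12-chlorododec-1-en-5-ol, via 6-chlorohexylmagnesium bromide 12 (not isolated)
Conditions: Mg, THF, rt; then CuI (10 mol%), 11, THF, −40 → 0 °C; aq. NH4Cl
Reagents that add atoms: magnesium, [Mg] (kept only in 12)
Why: Magnesium inserts selectively into the C–Br bond, and the CuI-catalysed Grignard opening of the terminal epoxide at its CH2 carbon (C11) leaves the C10–O bond intact, so the (S)-epoxide gives the (R)-carbinol.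

Step 9
Reactants: 13 (5R)-12-chlorododec-1-en-5-ol
Product: 14 [(2S,5R)-5-(7-chloroheptyl)oxolan-2-yl]methanol
Conditions: Co(modp)2 [bis(1-morpholinocarbamoyl-4,4-dimethylpentane-1,3-dionato)cobalt, divalent cobalt] (10 mol%), O2 (1 atm), t-BuOOH (10 mol%), i-PrOH, 55 °C
Reagents that add atoms: dioxygen, O=O
Why: Mukaiyama aerobic oxidative cyclisation of a pent-4-en-1-ol unit (5-exo closure, trapping of the primary radical by O2) is known to give 2,5-trans-oxolanylmethanols, so C7 should be set as (S), trans to the existing C10 centre.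

Step 10
Reactants: 14 [(2S,5R)-5-(7-chloroheptyl)oxolan-2-yl]methanol
Product: 15 (2S,5R)-5-(7-chloroheptyl)oxolane-2-carbaldehyde
Conditions: Dess–Martin periodinane, NaHCO3, CH2Cl2, 0 °C → rt; used crude
Reagents that add atoms: none
Why: Dess–Martin oxidation to the α-alkoxy aldehyde under buffered conditions that should not epimerise C7.

Step 11
Reactants: 9 (3S)-1-bromo-5-[(tert-butyldiphenylsilyl)oxy]-3-[(triethylsilyl)oxy]pentane; 15 (2S,5R)-5-(7-chloroheptyl)oxolane-2-carbaldehyde
Product: 17 (4R)-6-[(tert-butyldiphenylsilyl)oxy]-1-[(2S,5R)-5-(7-chloroheptyl)oxolan-2-yl]-4-[(triethylsilyl)oxy]hexan-1-ol as a mixture of epimers at the new carbinol (C6), via Grignard reagent 16 (not isolated)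
Conditions: Mg, THF, rt (9 → 16); then 15, THF, −78 °C; aq. NH4Cl
Reagents that add atoms: magnesium, [Mg] (kept only in 16)
Why: Grignard addition to the aldehyde forms the C5–C6 bond; the configuration at C6 is irrelevant here because the carbinol is oxidised next, and the primary chloride and silyl ethers are inert to the γ-silyloxy Grignard reagent at −78 °C.

Step 12
Reactants: 17 C6 carbinol mixture
Product: 18 (4R)-6-[(tert-butyldiphenylsilyl)oxy]-1-[(2S,5R)-5-(7-chloroheptyl)oxolan-2-yl]-4-[(triethylsilyl)oxy]hexan-1-one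
Conditions: Dess–Martin periodinane, NaHCO3, CH2Cl2, 0 °C → rt
Reagents that add atoms: none
Why: Dess–Martin oxidation converges both epimers to one ketone without epimerising the adjacent C7 centre.

Step 13
Reactants: 18 C6 ketone
Product: 19 (1R,4R)-6-[(tert-butyldiphenylsilyl)oxy]-1-[(2S,5R)-5-(7-chloroheptyl)oxolan-2-yl]-4-[(triethylsilyl)oxy]hexan-1-ol (target numbering 3R,6R,7S,10R)
Conditions: Zn(BH4)2, Et2O, −40 → −20 °C; aq. NH4Cl
Reagents that add atoms: none
Why: Chelation-controlled (Cram chelate) reduction: zinc bridges the ketone and oxolane oxygens and hydride attacks from the face of the C7–H, which should give the erythro (6R) alcohol; no alkene is present yet that could be hydroborated.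

Step 14
Reactants: 19 erythro alcohol (C17 chloride)
Product: 21 {7-[(2R,5S)-5-{(1R,4R)-6-[(tert-butyldiphenylsilyl)oxy]-1-hydroxy-4-[(triethylsilyl)oxy]hexyl}oxolan-2-yl]heptyl}triphenylphosphonium iodide, via C17 iodide 20 (not isolated)
Conditions: NaI, PPh3, NaHCO3, MeCN, reflux
Reagents that add atoms: sodium iodide, [Na+].[I-]; triphenylphosphine, c1ccc(cc1)P(c1ccccc1)c1ccccc1
Why: Finkelstein exchange in situ followed by SN2 quaternisation of triphenylphosphine by the primary iodide; the hydroxyl and silyl ethers are inert under the buffered neutral conditions.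

Step 15
Reactants: 21 phosphonium iodide; 2 (2E)-hepta-2,6-dienal
Product: 23 (1R,4R)-6-[(tert-butyldiphenylsilyl)oxy]-1-[(2S,5R)-5-[(7Z,9E)-tetradeca-7,9,13-trien-1-yl]oxolan-2-yl]-4-[(triethylsilyl)oxy]hexan-1-ol, via phosphorus ylide 22 (not isolated)
Conditions: NaN(SiMe3)2 (1.05 equiv), THF, −78 °C; then 2, −78 → 0 °C; aq. NH4Cl
Reagents that add atoms: none
Why: Wittig olefination of a non-stabilised ylide under lithium-free conditions should form C17=C18 with Z geometry while the (E) double bond of the enal is carried over unchanged; the remote secondary hydroxyl is less acidic than the phosphonium α-CH and should not quench the ylide.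

Step 16
Reactants: 23 triene triethylsilyl ether
Product: 24 (3R,6R)-1-[(tert-butyldiphenylsilyl)oxy]-6-[(2S,5R)-5-[(7Z,9E)-tetradeca-7,9,13-trien-1-yl]oxolan-2-yl]hexane-3,6-diol
Conditions: PPTS, MeOH, 0 °C → rt
Reagents that add atoms: none
Why: Mild acid-catalysed methanolysis removes the secondary triethylsilyl ether far faster than the primary TBDPS ether, and the acid is too weak to isomerise the diene.

Step 17
Reactants: 25 bis(tributyltin) oxide
Product: 26 bis(tributyltin) peroxide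
Conditions: H2O2 (anhydrous ethereal solution dried over MgSO4, 1.0 equiv), 4 Å molecular sieves, Et2O, 0 °C; filtration, cold concentration; used at once
Reagents that add atoms: hydrogen peroxide, OO
Why: Protolysis of the Sn–O–Sn bridge of (Bu3Sn)2O by hydrogen peroxide (stannoxane–hydroperoxide exchange at tin) places one Bu3Sn group on each peroxide oxygen, and removal of the water formed by the sieves drives the equilibrium to the distannyl peroxide.

Step 18
Reactants: 24 (3R,6R)-diol
Product: 27 (3R,6R)-1-[(tert-butyldiphenylsilyl)oxy]-6-[(2S,5R)-5-[(7Z,9E)-tetradeca-7,9,13-trien-1-yl]oxolan-2-yl]hexane-3,6-diyl bis(trifluoromethanesulfonate)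
Conditions: Tf2O (3 equiv), 2,6-di-tert-butyl-4-methylpyridine, CH2Cl2, −78 → −40 °C, diol added slowly to the anhydride; cold pentane, filtration; used at once
Reagents that add atoms: trifluoromethanesulfonic anhydride, O=S(=O)(OS(=O)(=O)C(F)(F)F)C(F)(F)F
Why: O-Sulfonylation of both secondary hydroxyls with retention at carbon; inverse addition to excess anhydride with a hindered non-nucleophilic pyridine should triflate the second hydroxyl before it can displace the first triflate.

Step 19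
Reactants: 27 (3R,6R)-bis(triflate); 26 bis(tributyltin) peroxide
Product: 28 tert-butyl(2-{(3S,6S)-6-[(2S,5R)-5-[(7Z,9E)-tetradeca-7,9,13-trien-1-yl]oxolan-2-yl]-1,2-dioxan-3-yl}ethoxy)diphenylsilane
Conditions: 26 (1.5 equiv), CH2Cl2 (0.01 M), −78 → 0 °C, dark; cold pentane, filtration through Florisil, chromatography
Reagents that add atoms: none
Why: One Sn–O oxygen of 26 displaces a triflate by SN2 to give an alkyl stannyl peroxide and Bu3SnOTf, and the second peroxide oxygen then closes ring B on the other triflate by 6-exo-tet SN2, each event with inversion, so that (3R,6R)-27 should give the (3S,6S)-dioxane. The closest known reaction type is the formation of cyclic dialkyl peroxides (1,2-dioxolanes and 1,2-dioxanes) from bis(triflates) and (Bu3Sn)2O2, with the alkaline H2O2 cyclisation of bis(sulfonates) as its older relative. Both new stereocentres (C3 and C6) are controlled by the carbinol configurations fixed in steps 4 and 13, which are transferred with inversion. The step needs substitution to outrun ionisation, elimination and intramolecular O-alkylation: the oxolane oxygen β to C6 and the two triflyloxy groups disfavour cationic character, the oxolane oxygen is itself deactivated by the vicinal C6 triflate, and the neutral non-basic stannyl peroxide avoids E2. High dilution favours the intramolecular second displacement over oligomeric peroxides, and the ring formed is the trans-diequatorial dioxane.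

Step 20
Reactants: 28 dioxane TBDPS ether
Product: 29 2-{(3S,6S)-6-[(2S,5R)-5-[(7Z,9E)-tetradeca-7,9,13-trien-1-yl]oxolan-2-yl]-1,2-dioxan-3-yl}ethan-1-ol
Conditions: HF·pyridine, pyridine, THF, 0 °C → rt
Reagents that add atoms: none
Why: Fluoride-mediated cleavage of the silyl ether under buffered conditions that the dialkyl peroxide and the triene tolerate.

Step 21
Reactants: 29 primary alcohol
Product: 30 2-{(3S,6S)-6-[(2S,5R)-5-[(7Z,9E)-tetradeca-7,9,13-trien-1-yl]oxolan-2-yl]-1,2-dioxan-3-yl}acetaldehyde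
Conditions: Dess–Martin periodinane, NaHCO3, CH2Cl2, 0 °C; used crude
Reagents that add atoms: none
Why: Dess–Martin oxidation is neutral and non-reducing, so the O–O bond survives, and the buffered medium avoids base-induced β-elimination of the C3 peroxy oxygen from the aldehyde.

Step 22
Reactants: 30 aldehyde
Product: 31 2-{(3S,6S)-6-[(2S,5R)-5-[(7Z,9E)-tetradeca-7,9,13-trien-1-yl]oxolan-2-yl]-1,2-dioxan-3-yl}acetic acid (target)
Conditions: NaClO2, NaH2PO4, 2-methylbut-2-ene (excess), t-BuOH/H2O, 0 °C → rt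
Reagents that add atoms: sodium chlorite, [Na+].[O-]Cl=O
Why: Pinnick oxidation converts the aldehyde to the acid under weakly acidic conditions, with 2-methylbut-2-ene scavenging HOCl so that the diene, the terminal alkene and the peroxide are spared.

**Compound list**

1 | pent-4-enal | C=CCCC=O | starting material
2 | (2E)-hepta-2,6-dienal | C=CCC/C=C/C=O | intermediate
3 | propane-1,3-diol | OCCCO | starting material
4 | 3-[(tert-butyldiphenylsilyl)oxy]propan-1-ol | OCCCO[Si](c1ccccc1)(c1ccccc1)C(C)(C)C | intermediate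
5 | 3-[(tert-butyldiphenylsilyl)oxy]propanal | O=CCCO[Si](c1ccccc1)(c1ccccc1)C(C)(C)C | intermediate
6 | (3R)-1-[(tert-butyldiphenylsilyl)oxy]hex-5-en-3-ol | C=CC[C@@H](O)CCO[Si](c1ccccc1)(c1ccccc1)C(C)(C)C | intermediate
7 | (3R)-1-[(tert-butyldiphenylsilyl)oxy]-3-[(triethylsilyl)oxy]hex-5-ene | C=CC[C@@H](O[Si](CC)(CC)CC)CCO[Si](c1ccccc1)(c1ccccc1)C(C)(C)C | intermediate
8 | (3R)-5-[(tert-butyldiphenylsilyl)oxy]-3-[(triethylsilyl)oxy]pentan-1-ol | OCC[C@@H](O[Si](CC)(CC)CC)CCO[Si](c1ccccc1)(c1ccccc1)C(C)(C)C | intermediate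
9 | (3S)-1-bromo-5-[(tert-butyldiphenylsilyl)oxy]-3-[(triethylsilyl)oxy]pentane | BrCC[C@@H](O[Si](CC)(CC)CC)CCO[Si](c1ccccc1)(c1ccccc1)C(C)(C)C | intermediate
10 | 1-bromo-6-chlorohexane | ClCCCCCCBr | starting material
11 | (2S)-2-(but-3-en-1-yl)oxirane | C=CCC[C@H]1CO1 | starting material
12 | 6-chlorohexylmagnesium bromide | ClCCCCCC[Mg]Br | intermediate
13 | (5R)-12-chlorododec-1-en-5-ol | ClCCCCCCC[C@@H](O)CCC=C | intermediate
14 | [(2S,5R)-5-(7-chloroheptyl)oxolan-2-yl]methanol | ClCCCCCCC[C@@H]1CC[C@@H](CO)O1 | intermediate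
15 | (2S,5R)-5-(7-chloroheptyl)oxolane-2-carbaldehyde | ClCCCCCCC[C@@H]1CC[C@@H](C=O)O1 | intermediate
16 | [(3S)-5-[(tert-butyldiphenylsilyl)oxy]-3-[(triethylsilyl)oxy]pentyl]magnesium bromide | Br[Mg]CC[C@@H](O[Si](CC)(CC)CC)CCO[Si](c1ccccc1)(c1ccccc1)C(C)(C)C | intermediate
17 | (4R)-6-[(tert-butyldiphenylsilyl)oxy]-1-[(2S,5R)-5-(7-chloroheptyl)oxolan-2-yl]-4-[(triethylsilyl)oxy]hexan-1-ol, C1 epimers | ClCCCCCCC[C@@H]1CC[C@@H](C(O)CC[C@@H](O[Si](CC)(CC)CC)CCO[Si](c2ccccc2)(c2ccccc2)C(C)(C)C)O1 | intermediate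
18 | (4R)-6-[(tert-butyldiphenylsilyl)oxy]-1-[(2S,5R)-5-(7-chloroheptyl)oxolan-2-yl]-4-[(triethylsilyl)oxy]hexan-1-one | ClCCCCCCC[C@@H]1CC[C@@H](C(=O)CC[C@@H](O[Si](CC)(CC)CC)CCO[Si](c2ccccc2)(c2ccccc2)C(C)(C)C)O1 | intermediate
19 | (1R,4R)-6-[(tert-butyldiphenylsilyl)oxy]-1-[(2S,5R)-5-(7-chloroheptyl)oxolan-2-yl]-4-[(triethylsilyl)oxy]hexan-1-ol | ClCCCCCCC[C@@H]1CC[C@@H]([C@H](O)CC[C@@H](O[Si](CC)(CC)CC)CCO[Si](c2ccccc2)(c2ccccc2)C(C)(C)C)O1 | intermediate
20 | (1R,4R)-6-[(tert-butyldiphenylsilyl)oxy]-1-[(2S,5R)-5-(7-iodoheptyl)oxolan-2-yl]-4-[(triethylsilyl)oxy]hexan-1-ol | ICCCCCCC[C@@H]1CC[C@@H]([C@H](O)CC[C@@H](O[Si](CC)(CC)CC)CCO[Si](c2ccccc2)(c2ccccc2)C(C)(C)C)O1 | intermediate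
21 | {7-[(2R,5S)-5-{(1R,4R)-6-[(tert-butyldiphenylsilyl)oxy]-1-hydroxy-4-[(triethylsilyl)oxy]hexyl}oxolan-2-yl]heptyl}triphenylphosphonium iodide | [I-].c1ccccc1[P+](c1ccccc1)(c1ccccc1)CCCCCCC[C@@H]1CC[C@@H]([C@H](O)CC[C@@H](O[Si](CC)(CC)CC)CCO[Si](c2ccccc2)(c2ccccc2)C(C)(C)C)O1 | intermediate
22 | ylide of 21 (triphenylphosphoranylidene at C17) | c1ccccc1P(c1ccccc1)(c1ccccc1)=CCCCCCC[C@@H]1CC[C@@H]([C@H](O)CC[C@@H](O[Si](CC)(CC)CC)CCO[Si](c2ccccc2)(c2ccccc2)C(C)(C)C)O1 | intermediate
23 | (1R,4R)-6-[(tert-butyldiphenylsilyl)oxy]-1-[(2S,5R)-5-[(7Z,9E)-tetradeca-7,9,13-trien-1-yl]oxolan-2-yl]-4-[(triethylsilyl)oxy]hexan-1-ol | C=CCC/C=C/C=C\CCCCCC[C@@H]1CC[C@@H]([C@H](O)CC[C@@H](O[Si](CC)(CC)CC)CCO[Si](c2ccccc2)(c2ccccc2)C(C)(C)C)O1 | intermediate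
24 | (3R,6R)-1-[(tert-butyldiphenylsilyl)oxy]-6-[(2S,5R)-5-[(7Z,9E)-tetradeca-7,9,13-trien-1-yl]oxolan-2-yl]hexane-3,6-diol | C=CCC/C=C/C=C\CCCCCC[C@@H]1CC[C@@H]([C@H](O)CC[C@@H](O)CCO[Si](c2ccccc2)(c2ccccc2)C(C)(C)C)O1 | intermediate
25 | bis(tributyltin) oxide (hexabutyldistannoxane) | CCCC[Sn](CCCC)(CCCC)O[Sn](CCCC)(CCCC)CCCC | starting material
26 | bis(tributyltin) peroxide | CCCC[Sn](CCCC)(CCCC)OO[Sn](CCCC)(CCCC)CCCC | intermediate
27 | (3R,6R)-1-[(tert-butyldiphenylsilyl)oxy]-6-[(2S,5R)-5-[(7Z,9E)-tetradeca-7,9,13-trien-1-yl]oxolan-2-yl]hexane-3,6-diyl bis(trifluoromethanesulfonate) | C=CCC/C=C/C=C\CCCCCC[C@@H]1CC[C@@H]([C@H](OS(=O)(=O)C(F)(F)F)CC[C@@H](OS(=O)(=O)C(F)(F)F)CCO[Si](c2ccccc2)(c2ccccc2)C(C)(C)C)O1 | intermediate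
28 | tert-butyl(2-{(3S,6S)-6-[(2S,5R)-5-[(7Z,9E)-tetradeca-7,9,13-trien-1-yl]oxolan-2-yl]-1,2-dioxan-3-yl}ethoxy)diphenylsilane | C=CCC/C=C/C=C\CCCCCC[C@@H]1CC[C@@H]([C@@H]2CC[C@@H](CCO[Si](c3ccccc3)(c3ccccc3)C(C)(C)C)OO2)O1 | intermediate
29 | 2-{(3S,6S)-6-[(2S,5R)-5-[(7Z,9E)-tetradeca-7,9,13-trien-1-yl]oxolan-2-yl]-1,2-dioxan-3-yl}ethan-1-ol | C=CCC/C=C/C=C\CCCCCC[C@@H]1CC[C@@H]([C@@H]2CC[C@@H](CCO)OO2)O1 | intermediate
30 | 2-{(3S,6S)-6-[(2S,5R)-5-[(7Z,9E)-tetradeca-7,9,13-trien-1-yl]oxolan-2-yl]-1,2-dioxan-3-yl}acetaldehyde | C=CCC/C=C/C=C\CCCCCC[C@@H]1CC[C@@H]([C@@H]2CC[C@@H](CC=O)OO2)O1 | intermediate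
31 | 2-{(3S,6S)-6-[(2S,5R)-5-[(7Z,9E)-tetradeca-7,9,13-trien-1-yl]oxolan-2-yl]-1,2-dioxan-3-yl}acetic acid | C=CCC/C=C/C=C\CCCCCC[C@@H]1CC[C@@H]([C@@H]2CC[C@@H](CC(=O)O)OO2)O1 | target

**Step count**

Total: 22 steps. Longest linear sequence: 17 steps (steps 2–7, 11–16, 18–22, from propane-1,3-diol).

**Steps most likely to fail**

Step 19 (with the triflation of step 18 feeding it). The bis(triflate) may be lost before or during peroxide transfer through ionisation, elimination or intramolecular O-alkylation by the oxolane oxygen at C3 (six-membered oxonium ion), and oligomeric peroxides may compete with ring closure. The fallback makes the two C–O bonds one after the other with a protected hydroperoxide; it sets out from 23 and returns at 28. The free C6 hydroxyl of 23 is mesylated (MsCl, Et3N, CH2Cl2, 0 °C) to give the C6 methanesulfonate F1. PPTS in MeOH removes the triethylsilyl group to give the C3 alcohol F2. Triflation (Tf2O, 2,6-lutidine, CH2Cl2, −78 °C) gives the C3 triflate F3, which is not isolated. It is displaced with inversion by the potassium salt of 2-methoxyprop-2-yl hydroperoxide (KOtBu, THF/DMF, −40 → 0 °C) to give the (3S)-peroxyketal F4. Aqueous acetic acid in THF frees the (3S)-hydroperoxide F5. KOtBu with 18-crown-6 in THF at 0 °C then closes ring B by 6-exo-tet displacement of the C6 mesylate with inversion, giving 28.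

Step 15. Z-selectivity at C17=C18 may erode with the enal partner, and the free C6 hydroxyl may take up part of the base. The fallback fixes both double-bond geometries by stereospecific steps; it sets out from 19 and returns at 23. Chloride 19 is converted with NaI in acetone into iodide 20, here isolated. Oxidation with trimethylamine N-oxide in DMSO (Ganem-type oxidation of a primary iodide) gives the C17 aldehyde F6. Stork–Zhao olefination (Ph3P=CHI from (iodomethyl)triphenylphosphonium iodide and NaN(SiMe3)2, THF/DMPU, −78 °C) gives the (Z)-vinyl iodide F7. Suzuki–Miyaura coupling (Pd(PPh3)4, zerovalent palladium, aqueous KOH, THF, rt) with (E)-2-(hexa-1,5-dien-1-yl)-4,4,5,5-tetramethyl-1,3,2-dioxaborolane F8 (from hex-1-en-5-yne and pinacolborane with catalytic Cp2Zr(H)Cl) joins C18 to C19 with retention at both alkenes and gives 23.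

Step 13. Incomplete chelation would give poor facial selectivity at C6, and the wrong C6 epimer would end as the cis-dioxane. The fallback sets C6 by addition and inversion instead of reduction; it sets out from aldehyde 15 (with Grignard reagent 16) and returns at 19. Addition of 16 to 15 precomplexed with MgBr2·OEt2 in CH2Cl2 at −78 °C should give, under chelation control, the threo (6S) alcohol F9. Mitsunobu inversion (4-nitrobenzoic acid, PPh3, DIAD, toluene, 0 °C → rt) gives the (6R) 4-nitrobenzoate F10, and K2CO3 in MeOH releases 19.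

**Further compounds**

F1 | step 19 | C6 methanesulfonate of 23 (3R,6R; C3 triethylsilyl ether) | C=CCC/C=C/C=C\CCCCCC[C@@H]1CC[C@@H]([C@H](OS(C)(=O)=O)CC[C@@H](O[Si](CC)(CC)CC)CCO[Si](c2ccccc2)(c2ccccc2)C(C)(C)C)O1
F2 | step 19 | C6 methanesulfonate with free C3 hydroxyl (3R,6R) | C=CCC/C=C/C=C\CCCCCC[C@@H]1CC[C@@H]([C@H](OS(C)(=O)=O)CC[C@@H](O)CCO[Si](c2ccccc2)(c2ccccc2)C(C)(C)C)O1
F3 | step 19 | C3 triflate C6 methanesulfonate (3R,6R) | C=CCC/C=C/C=C\CCCCCC[C@@H]1CC[C@@H]([C@H](OS(C)(=O)=O)CC[C@@H](OS(=O)(=O)C(F)(F)F)CCO[Si](c2ccccc2)(c2ccccc2)C(C)(C)C)O1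
F4 | step 19 | (3S)-C3 2-methoxyprop-2-yl peroxide C6 methanesulfonate | C=CCC/C=C/C=C\CCCCCC[C@@H]1CC[C@@H]([C@H](OS(C)(=O)=O)CC[C@H](OOC(C)(C)OC)CCO[Si](c2ccccc2)(c2ccccc2)C(C)(C)C)O1
F5 | step 19 | (3S)-C3 hydroperoxide C6 methanesulfonate | C=CCC/C=C/C=C\CCCCCC[C@@H]1CC[C@@H]([C@H](OS(C)(=O)=O)CC[C@H](OO)CCO[Si](c2ccccc2)(c2ccccc2)C(C)(C)C)O1
F6 | step 15 | C17 aldehyde (7-oxoheptyl analogue of 19) | O=CCCCCCC[C@@H]1CC[C@@H]([C@H](O)CC[C@@H](O[Si](CC)(CC)CC)CCO[Si](c2ccccc2)(c2ccccc2)C(C)(C)C)O1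
F7 | step 15 | (17Z)-18-iodo alkene [(Z)-8-iodooct-7-en-1-yl analogue of 19] | I/C=C\CCCCCC[C@@H]1CC[C@@H]([C@H](O)CC[C@@H](O[Si](CC)(CC)CC)CCO[Si](c2ccccc2)(c2ccccc2)C(C)(C)C)O1
F8 | step 15 | (E)-2-(hexa-1,5-dien-1-yl)-4,4,5,5-tetramethyl-1,3,2-dioxaborolane | C=CCC/C=C/B1OC(C)(C)C(C)(C)O1
F9 | step 13 | (1S,4R)-6-[(tert-butyldiphenylsilyl)oxy]-1-[(2S,5R)-5-(7-chloroheptyl)oxolan-2-yl]-4-[(triethylsilyl)oxy]hexan-1-ol (threo, 6S) | ClCCCCCCC[C@@H]1CC[C@@H]([C@@H](O)CC[C@@H](O[Si](CC)(CC)CC)CCO[Si](c2ccccc2)(c2ccccc2)C(C)(C)C)O1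
F10 | step 13 | 4-nitrobenzoate of 19 (6R) | ClCCCCCCC[C@@H]1CC[C@@H]([C@H](OC(=O)c2ccc(cc2)[N+](=O)[O-])CC[C@@H](O[Si](CC)(CC)CC)CCO[Si](c2ccccc2)(c2ccccc2)C(C)(C)C)O1
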